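The constants were hidden, so I built one from the two earlier runs. I needed it to choose whether the next flask could keep its J or should be charged with less.

in all of them: E 5 mol%; J 8.9 mM

|  | L | remark | time |
|---|---|---|---|
| teal | 0.83 M (fed, over 12 min) | run made earlier; the fed solution adds 0.50 times the starting volume |  |
| blue | 1.3 M (fed, over 12 min) | run made earlier; the fed solution adds 0.50 times the starting volume |  |
| flask | 0.59 M (fed, over 12 min) | the fed solution adds 0.50 times the starting volume | 25 min |

| run | time / min | X / % | L / % |
|---|---|---|---|
| teal | 0.833 | 0 | 10 |
| teal | 2.50 | 0 | 21 |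
| teal | 4.00 | 3 | 32 |
| teal | 6.00 | 1 | 47 |
| teal | 10.0 | 7 | 74 |
| teal | 12.0 | 14 | 87 |
| teal | 15.0 | 23 | 78 |
| blue | 0.833 | 0 | 8 |
| blue | 2.50 | 0 | 19 |
| blue | 4.00 | 2 | 33 |
| blue | 6.00 | 6 | 46 |
| blue | 10.0 | 16 | 68 |
| blue | 12.0 | 24 | 75 |
| blue | 15.0 | 41 | 60 |

(readings scatter by 1.5 percentage points)

- amounts are per litre of the starting volume; all of the dose is in the solution fed
- the average divides the monomer in chains by the number of chains begun, living and dead together
- reactions considered so far: L + E -> Q + X; L + Q -> X + Q; E + J -> Z
- the earlier runs do not show the number of chains; that part of a forecast is a guess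
- percentages count the whole charge, also what has not yet gone in

* average number of monomer units in a chain (chains begun, living or dead) at 25 min
* part of the L that has reacted at 25 min

I first defined the working initiator as the E charged minus the J, since E + J -> Z takes E one for one. Per litre of starting volume, that was 32.6 mM in teal, 56.1 mM in blue and 20.6 mM in the new flask, so J cost that flask 30.2 % of its E.

After the feed the volume stood still, and I integrated the decay of L with one average coefficient k, L(t) = L(end of feed) exp(-k(t - end of feed)), which is an average over the stretch and no constant, since Q may still be building there. Between 12.0 min and 15.0 min the readings gave k as 0.0364 min⁻¹ in teal and 0.0744 min⁻¹ in blue. Dividing k by the working initiator gave the pull, 1.12 M⁻¹ min⁻¹ in teal and 1.33 M⁻¹ min⁻¹ in blue. Both are rough readings, and I took teal's, since teal lies nearer the flask in L. X at the end of the feed per working initiator read 4.29 M⁻¹ in teal and 4.28 M⁻¹ in blue.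

For the new flask I therefore reckoned 8.85 % reacted by 12 min, then k = 0.0230 min⁻¹, which gave 32.4 % at 25 min. That was enough to read, so I kept J. The readings show no chain count, so I reckoned no chain length.

The forecast gave 27 % and 11, from “about 0.02/min after the feed and about 6% reacted by 12 min”; my figure for the part reacted stood higher.

The flask gave 32.0 % and 12.1.

    L + E → Q + X (k = 0.210 M⁻¹ min⁻¹)
    L + Q → X + Q, rate k2*[Q]*[L] (k = 2.70 M⁻¹ min⁻¹)
    E + J → Z (k = 3900 M⁻¹ min⁻¹)

Between 12.0 min and 25.0 min, L fell at an average 0.0241 min⁻¹, against the 0.0230 min⁻¹ from the pull. On chain length, the largest single effect among the simulated runs was the length of the run: left ten times as long, the flask reached 30.0 against 12.1.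

For the neighbour flask charged with 0.0036 M of J, the working initiator is 25.9 mM, and the same reckoning gives 39.0 %; the computed result is 38.1 %.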